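**Plan**

1. Retrosynthesis: the C7–O–C1′ ether is cut first (Mitsunobu), then the C3=C4 unsaturation and the O7 benzyl group are taken back, then O1 is excised from between C8a and C2 to leave an indan-1-one, whose aryl–acyl bond and three-carbon chain lead back to syringaldehyde and Meldrum's acid.
2. Forward: ring A comes complete from syringaldehyde; a five-membered ketone ring is closed on it by Friedel–Crafts acylation and widened to the six-membered lactone by oxygen insertion; dehydrogenation and debenzylation give the 7-hydroxycoumarin, and the ten-carbon chain, made from geraniol in two steps, is joined last.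
3. Enabling feature: in ring A (C4a, C5, C6, C7, C8, C8a) the oxygens on C6, C7 and C8 lie symmetrically about the C4a–C7 axis, so C5 and C8a are equivalent in the arylpropanoic acid; the acyl carbon can bond to only one kind of ring carbon, and that carbon becomes C8a, the atom that receives O1.
4. Stereochemistry: the only stereocentres, C2′ and C3′ of the oxirane (both R), are set together by Sharpless asymmetric epoxidation with D-(−)-diethyl tartrate on the 2′E-alkene inherited from geraniol; the 5′E-alkene comes from the singlet-oxygen ene reaction.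

Key step: step 4

Remark: coumarin locants (O1, C2 … C8a) are used for the bicycle, indanone locants where stated, and primed locants C1′–C8′ for the geraniol-derived chain; intermediates 10, 12 and 13 are racemic and transient, so no configuration is assigned to them.

**Route**

Step 1
Reactants: 1 syringaldehyde (4-hydroxy-3,5-dimethoxybenzaldehyde); 2 benzyl bromide
Product: 3 4-(benzyloxy)-3,5-dimethoxybenzaldehyde
Conditions: K2CO3, DMF, 60 °C
Reagents that add atoms: none
Why: Williamson etherification of the phenoxide with a reactive benzylic bromide should proceed cleanly, the aldehyde being inert to K2CO3.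

Step 2
Reactants: 3 4-(benzyloxy)-3,5-dimethoxybenzaldehyde; 4 Meldrum's acid (2,2-dimethyl-1,3-dioxane-4,6-dione)
Product: 7 3-[4-(benzyloxy)-3,5-dimethoxyphenyl]propanoic acid, via arylidene Meldrum's acid 5 (not isolated), via arylmethyl Meldrum's acid 6 (not isolated)
Conditions: HCO2H–Et3N (5:2), 100 °C; then aq. HCl
Reagents that add atoms: none
Why: Knoevenagel condensation gives 5, formate reduces its strongly electrophilic alkene by conjugate hydride transfer to 6, and at 100 °C the water released in the condensation opens the dioxanedione, which loses acetone and CO2 to leave the acid, the benzyl ether being safe because no hydrogenation catalyst is present.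

Step 3
Reactants: 7 3-[4-(benzyloxy)-3,5-dimethoxyphenyl]propanoic acid
Product: 9 6-(benzyloxy)-5,7-dimethoxy-2,3-dihydro-1H-inden-1-one, via acid chloride 8 (not isolated)
Conditions: (COCl)2, DMF (cat.), CH2Cl2, 0 °C to rt; evaporate; SnCl4 (1.1 equiv), CH2Cl2, −20 to 0 °C
Reagents that add atoms: none
Why: Intramolecular Friedel–Crafts acylation should occur at the ring carbon ortho to one methoxy group and para to the other, and since the two carbons ortho to the chain are equivalent by the mirror symmetry of 7 only one indanone can form.

Step 4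
Reactants: 9 6-(benzyloxy)-5,7-dimethoxy-2,3-dihydro-1H-inden-1-one
Product: 11 7-(benzyloxy)-6,8-dimethoxychroman-2-one, via Criegee adduct 10 (not isolated)
Conditions: mCPBA (1.5 equiv), CF3CO2H (1 equiv), CH2Cl2, 0 °C to rt, dark
Reagents that add atoms: 3-chloroperoxybenzoic acid (mCPBA), OOC(=O)c1cccc(Cl)c1
Why: The acid-activated ketone of 9 adds the peracid to give Criegee adduct 10, in which the aryl carbon C7a (indanone locant), antiperiplanar to the O–O bond, shifts from carbon to the proximal peroxide oxygen as 3-chlorobenzoate leaves (Baeyer–Villiger oxidation). The closest known reaction type is the peracid oxidation of methoxy-substituted indan-1-ones to 3,4-dihydrocoumarins. The six-membered lactone is not closed end to end but arises by one-atom ring expansion of the five-membered ketone: O1–C2 forms in the addition and O1–C8a in the 1,2-shift. No stereocentre is formed. The step needs aryl rather than methylene migration, which the methoxy groups ortho and para to the migrating carbon secure by stabilising its electron deficiency in the transition state, the benzyloxy group meta to it being a spectator. It also needs the peracid to spare the electron-rich arene, which the acyl substituent secures before insertion and the limited excess of oxidant after it.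

Step 5
Reactants: 11 7-(benzyloxy)-6,8-dimethoxychroman-2-one
Product: 14 7-(benzyloxy)-6,8-dimethoxy-2H-chromen-2-one, via 3-phenylselanyl lactone 12 (not isolated), via selenoxide 13 (not isolated)
Conditions: LiN(SiMe3)2, THF, −78 °C; PhSeBr, −78 °C; then AcOH, 30% H2O2, 0 °C to rt
Reagents that add atoms: none
Why: The lithium enolate at C3 should be selenenylated by PhSeBr, and after oxidation the selenoxide can only undergo syn-elimination with a C4 hydrogen, giving the conjugated coumarin (selenoxide elimination).

Step 6
Reactants: 14 7-(benzyloxy)-6,8-dimethoxy-2H-chromen-2-one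
Product: 15 isofraxidin (7-hydroxy-6,8-dimethoxy-2H-chromen-2-one)
Conditions: BCl3 (2 equiv), pentamethylbenzene (3 equiv), CH2Cl2, −78 °C; then H2O
Reagents that add atoms: none
Why: Lewis-acid cleavage of the aryl benzyl ether, with the benzyl cation trapped by pentamethylbenzene (Friedel–Crafts benzylation of the scavenger), should be faster at −78 °C than cleavage of the two aryl methyl ethers and should leave the lactone intact.

Step 7
Reactants: 16 geraniol ((2E)-3,7-dimethylocta-2,6-dien-1-ol)
Product: 18 (2E,5E)-3,7-dimethylocta-2,5-diene-1,7-diol, via allylic hydroperoxide 17 (not isolated)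
Conditions: O2, visible light, 5,10,15,20-tetraphenylporphyrin (metal-free, cat.), CH2Cl2, 0 °C; then PPh3, 0 °C to rt; chromatography
Reagents that add atoms: dioxygen, O=O
Why: In the Schenck ene reaction singlet oxygen should attack the more electron-rich 6,7-alkene and, on abstraction of a C5 hydrogen, place the hydroperoxide on C7 with the alkene moved to C5–C6 in the E geometry, PPh3 then reducing the hydroperoxide, and the regioisomer from abstraction at a methyl group is removed by chromatography.

Step 8
Reactants: 18 (2E,5E)-3,7-dimethylocta-2,5-diene-1,7-diol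
Product: 19 {(2R,3R)-3-[(2E)-4-hydroxy-4-methylpent-2-en-1-yl]-3-methyloxiran-2-yl}methanol
Conditions: Ti(OiPr)4 (10–20 mol%), D-(−)-diethyl tartrate, tBuOOH (in decane), 4 Å MS, CH2Cl2, −20 °C
Reagents that add atoms: tert-butyl hydroperoxide, CC(C)(C)OO
Why: In the Sharpless asymmetric epoxidation the primary allylic alcohol binds the titanium tartrate catalyst and D-(−)-diethyl tartrate directs oxygen to the alkene face that gives the (2R,3R)-oxirane, both stereocentres being set together and stereospecifically from the E-alkene, while the tertiary allylic alcohol and its disubstituted alkene react far more slowly.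

Step 9
Reactants: 15 isofraxidin; 19 {(2R,3R)-3-[(2E)-4-hydroxy-4-methylpent-2-en-1-yl]-3-methyloxiran-2-yl}methanol
Product: 20 7-{[(2R,3R)-3-[(2E)-4-hydroxy-4-methylpent-2-en-1-yl]-3-methyloxiran-2-yl]methoxy}-6,8-dimethoxy-2H-chromen-2-one
Conditions: PPh3, DIAD, THF, 0 °C to rt
Reagents that add atoms: none
Why: In the Mitsunobu etherification the acidic 7-hydroxycoumarin should displace the oxyphosphonium group at the primary carbon C1′, which is not a stereocentre, so the oxirane configuration is carried over unchanged and the tertiary alcohol is not activated.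

**Compound list**

1 | syringaldehyde (4-hydroxy-3,5-dimethoxybenzaldehyde) | COc1cc(C=O)cc(OC)c1O | starting material
2 | benzyl bromide | BrCc1ccccc1 | starting material
3 | 4-(benzyloxy)-3,5-dimethoxybenzaldehyde | COc1cc(C=O)cc(OC)c1OCc1ccccc1 | intermediate
4 | Meldrum's acid (2,2-dimethyl-1,3-dioxane-4,6-dione) | CC1(C)OC(=O)CC(=O)O1 | starting material
5 | 5-[4-(benzyloxy)-3,5-dimethoxybenzylidene]-2,2-dimethyl-1,3-dioxane-4,6-dione | COc1cc(C=C2C(=O)OC(C)(C)OC2=O)cc(OC)c1OCc1ccccc1 | intermediate
6 | 5-[4-(benzyloxy)-3,5-dimethoxybenzyl]-2,2-dimethyl-1,3-dioxane-4,6-dione | COc1cc(CC2C(=O)OC(C)(C)OC2=O)cc(OC)c1OCc1ccccc1 | intermediate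
7 | 3-[4-(benzyloxy)-3,5-dimethoxyphenyl]propanoic acid | COc1cc(CCC(O)=O)cc(OC)c1OCc1ccccc1 | intermediate
8 | 3-[4-(benzyloxy)-3,5-dimethoxyphenyl]propanoyl chloride | COc1cc(CCC(Cl)=O)cc(OC)c1OCc1ccccc1 | intermediate
9 | 6-(benzyloxy)-5,7-dimethoxy-2,3-dihydro-1H-inden-1-one | COc1cc2CCC(=O)c2c(OC)c1OCc1ccccc1 | intermediate
10 | Criegee adduct, 6-(benzyloxy)-1-hydroxy-5,7-dimethoxy-2,3-dihydro-1H-inden-1-yl 3-chlorobenzenecarboperoxoate (racemic) | COc1cc2CCC(O)(OOC(=O)c3cccc(Cl)c3)c2c(OC)c1OCc1ccccc1 | intermediate
11 | 7-(benzyloxy)-6,8-dimethoxychroman-2-one | COc1cc2CCC(=O)Oc2c(OC)c1OCc1ccccc1 | intermediate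
12 | 7-(benzyloxy)-6,8-dimethoxy-3-(phenylselanyl)chroman-2-one (racemic) | COc1cc2CC([Se]c3ccccc3)C(=O)Oc2c(OC)c1OCc1ccccc1 | intermediate
13 | 7-(benzyloxy)-6,8-dimethoxy-3-(phenylseleninyl)chroman-2-one | COc1cc2CC([Se](=O)c3ccccc3)C(=O)Oc2c(OC)c1OCc1ccccc1 | intermediate
14 | 7-(benzyloxy)-6,8-dimethoxy-2H-chromen-2-one | COc1cc2ccc(=O)oc2c(OC)c1OCc1ccccc1 | intermediate
15 | isofraxidin (7-hydroxy-6,8-dimethoxy-2H-chromen-2-one) | COc1cc2ccc(=O)oc2c(OC)c1O | intermediate
16 | geraniol ((2E)-3,7-dimethylocta-2,6-dien-1-ol) | CC(C)=CCC/C(C)=C/CO | starting material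
17 | (2E,5E)-7-hydroperoxy-3,7-dimethylocta-2,5-dien-1-ol | CC(C)(OO)/C=C/C/C(C)=C/CO | intermediate
18 | (2E,5E)-3,7-dimethylocta-2,5-diene-1,7-diol | CC(C)(O)/C=C/C/C(C)=C/CO | intermediate
19 | {(2R,3R)-3-[(2E)-4-hydroxy-4-methylpent-2-en-1-yl]-3-methyloxiran-2-yl}methanol | OC[C@H]1O[C@]1(C)C/C=C/C(C)(C)O | intermediate
20 | 7-{[(2R,3R)-3-[(2E)-4-hydroxy-4-methylpent-2-en-1-yl]-3-methyloxiran-2-yl]methoxy}-6,8-dimethoxy-2H-chromen-2-one | COc1cc2ccc(=O)oc2c(OC)c1OC[C@H]1O[C@]1(C)C/C=C/C(C)(C)O | target

**Step count**

Total: 9 steps. Longest linear sequence: 7 steps (steps 1–6 and 9); the side-chain branch is steps 7 and 8.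

**Steps most likely to fail, with fallbacks**

Step 5. The lithium enolate of the aryl lactone may open to a ketene phenoxide or condense with unreacted lactone, and selenenylation may occur twice at C3. The fallback sets out from chromanone 11. Hydrogenolysis (H2, Pd/C, EtOAc, rt) should remove the benzyl group to give 7-hydroxy-6,8-dimethoxychroman-2-one F1. With the free hydroxyl para to C4a, DDQ in dioxane should abstract hydride from C4 through a para-quinone methide that tautomerises to the coumarin. This gives isofraxidin 15, where the route is rejoined; steps 5 and 6 are both replaced.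

Step 3. SnCl4 and the HCl released may cleave the benzyl ether or the methoxy group that ends up next to the ketone, and intermolecular acylation may compete with ring closure. The fallback sets out from aldehyde 3 and Meldrum's acid 4. The reductive condensation is stopped at the dioxanedione stage (HCO2H–Et3N at room temperature, or NaBH4 reduction of arylidene 5), so that 5-[4-(benzyloxy)-3,5-dimethoxybenzyl]-2,2-dimethyl-1,3-dioxane-4,6-dione 6 is isolated. Heating 6 with Sc(OTf)3 (10 mol%) in MeNO2 at 100 °C should bring about a catalytic intramolecular Friedel–Crafts acylation by the dioxanedione, with loss of acetone and CO2. This gives indanone 9, where the route is rejoined, without an acid chloride or a stoichiometric Lewis acid; the detour makes no compound that is absent from the compound list (F0).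

Step 7. The ene reaction may be poorly regioselective, since hydrogen abstraction from a terminal methyl group competes with abstraction from C5 and puts the hydroperoxide on C6; some attack on the 2,3-alkene is also possible. The fallback sets out from geraniol 16 and fixes the oxygen at C7 by epoxide chemistry:
- Acetylation (Ac2O, pyridine) gives geranyl acetate F2.
- mCPBA with NaHCO3 in CH2Cl2 at 0 °C should epoxidise the more electron-rich distal alkene to give (2E)-6,7-epoxy-3,7-dimethyloct-2-en-1-yl acetate F3.
- Phenylselenide anion (PhSeSePh, NaBH4, EtOH) should open the oxirane at the less hindered C6 to give (2E)-7-hydroxy-3,7-dimethyl-6-(phenylselanyl)oct-2-en-1-yl acetate F4.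
- H2O2 in THF oxidises this to (2E)-7-hydroxy-3,7-dimethyl-6-(phenylseleninyl)oct-2-en-1-yl acetate F5, which can only eliminate toward C5 because C7 bears no hydrogen, giving (2E,5E)-7-hydroxy-3,7-dimethylocta-2,5-dien-1-yl acetate F6.
- Methanolysis (K2CO3, MeOH) returns to diol 18; any acetate lost earlier under the borohydride conditions only anticipates this last operation.

**Further compounds**

F1 | step 5 | 7-hydroxy-6,8-dimethoxychroman-2-one | COc1cc2CCC(=O)Oc2c(OC)c1O
F0 | step 3 | none | none
F2 | step 7 | geranyl acetate, (2E)-3,7-dimethylocta-2,6-dien-1-yl acetate | CC(C)=CCC/C(C)=C/COC(C)=O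
F3 | step 7 | (2E)-6,7-epoxy-3,7-dimethyloct-2-en-1-yl acetate (racemic) | CC1(C)OC1CC/C(C)=C/COC(C)=O
F4 | step 7 | (2E)-7-hydroxy-3,7-dimethyl-6-(phenylselanyl)oct-2-en-1-yl acetate (racemic) | CC(C)(O)C([Se]c1ccccc1)CC/C(C)=C/COC(C)=O
F5 | step 7 | (2E)-7-hydroxy-3,7-dimethyl-6-(phenylseleninyl)oct-2-en-1-yl acetate | CC(C)(O)C([Se](=O)c1ccccc1)CC/C(C)=C/COC(C)=O
F6 | step 7 | (2E,5E)-7-hydroxy-3,7-dimethylocta-2,5-dien-1-yl acetate | CC(C)(O)/C=C/C/C(C)=C/COC(C)=O
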